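**Assumption:** positions are labelled C1–C15 as in eudesmanolides (lactone carbonyl C12, carbinol carbons C6 and C8, side chain C1–C4), and commercial (S)-(−)-citronellol of high enantiomeric purity supplies C4.

**Retrosynthetic overview**
1. Target ← britannilactone 26 by double acetylation; the exo-methylene comes from enolate Mannich methylenation of the cis-fused lactone.
2. Ring order: the γ-lactone is closed first (C8–O onto the C12 ester), then the cyclohexene by ring-closing metathesis forming C5=C10.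
3. C8–O ← Felkin–Anh reduction of a methallyl ketone made from a Weinreb amide and 2-methylallylmagnesium chloride.
4. Key C6–C7 bond ← intermolecular MgCl2-catalysed Evans anti-aldol of succinate imide 13 with α-methylene aldehyde 9 (sets C6 and C7).
5. Aldehyde 9 ← (S)-citronellol by ozonolysis, protecting-group exchange, oxidation and Mannich α-methylenation.

**Route**

Step 1
Reactants: 1 (S)-citronellol
Product: 2 (3S)-3,7-dimethyloct-6-en-1-yl acetate
Conditions: Ac2O, pyridine, DMAP (cat.), CH2Cl2, 0 °C to rt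
Reagents that add atoms: acetic anhydride, CC(=O)OC(C)=O
Why: DMAP-catalysed acylation (nucleophilic acyl substitution) masks the primary alcohol so that the two chain ends stay distinguishable after alkene cleavage, and no stereocentre is touched.

Step 2
Reactants: 2 (3S)-3,7-dimethyloct-6-en-1-yl acetate
Product: 4 (3S)-6-hydroxy-3-methylhexyl acetate, via aldehyde 3 (not isolated)
Conditions: O3, CH2Cl2/MeOH, −78 °C; then NaBH4, −78 to 0 °C
Reagents that add atoms: ozone, [O-][O+]=O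
Why: Ozonolysis of the electron-rich trisubstituted alkene with reductive borohydride work-up gives the primary alcohol while the acetate survives the cold conditions, and the methyl-bearing stereocentre is remote from the reacting site.

Step 3
Reactants: 4 (3S)-6-hydroxy-3-methylhexyl acetate
Product: 5 (3S)-6-[(tert-butyldiphenylsilyl)oxy]-3-methylhexyl acetate
Conditions: t-BuPh2SiCl, imidazole, DMF, rt
Reagents that add atoms: tert-butyl(chloro)diphenylsilane, CC(C)(C)[Si](Cl)(c1ccccc1)c1ccccc1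
Why: Imidazole-promoted silylation of the unhindered primary alcohol installs a silyl ether that is robust to the base, acid, organometallic and hydride steps ahead.

Step 4
Reactants: 5 (3S)-6-[(tert-butyldiphenylsilyl)oxy]-3-methylhexyl acetate
Product: 6 (3S)-6-[(tert-butyldiphenylsilyl)oxy]-3-methylhexan-1-ol
Conditions: K2CO3 (0.2 equiv), MeOH, rt
Reagents that add atoms: none
Why: Base-catalysed transesterification (methanolysis) removes the acetate selectively because the tert-butyldiphenylsilyl ether is inert to carbonate in methanol.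

Step 5
Reactants: 6 (3S)-6-[(tert-butyldiphenylsilyl)oxy]-3-methylhexan-1-ol
Product: 7 (3S)-6-[(tert-butyldiphenylsilyl)oxy]-3-methylhexanal
Conditions: PhI(OAc)2, TEMPO (10 mol%), CH2Cl2, rt
Reagents that add atoms: none
Why: TEMPO-catalysed oxoammonium oxidation stops cleanly at the aldehyde, and the stereocentre is β to the new carbonyl so it cannot epimerise.

Step 6
Reactants: 7 (3S)-6-[(tert-butyldiphenylsilyl)oxy]-3-methylhexanal
Product: 9 (3S)-6-[(tert-butyldiphenylsilyl)oxy]-3-methyl-2-methylidenehexanal, via Mannich base 8 (not isolated)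
Conditions: CH2=NMe2+ I−, Et3N, CH2Cl2, rt
Reagents that add atoms: N,N-dimethylmethylideneammonium iodide (Eschenmoser's salt), C=[N+](C)C.[I-]
Why: A Mannich reaction of the aldehyde enol with the iminium salt followed by β-elimination of dimethylamine gives the non-enolisable α-methylene aldehyde, and the transient C2 centre is destroyed while the neighbouring 3S centre is not acidic.

Step 7
Reactants: 10 4-(tert-butoxy)-4-oxobutanoic acid; 11 (4R)-4-benzyl-1,3-oxazolidin-2-one
Product: 13 tert-butyl 4-[(4R)-4-benzyl-2-oxo-1,3-oxazolidin-3-yl]-4-oxobutanoate, via mixed anhydride 12 (not isolated)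
Conditions: t-BuCOCl, Et3N, THF, −20 °C; then 11, LiCl, −20 °C to rt
Reagents that add atoms: none
Why: N-acylation of the oxazolidinone through the pivalic mixed anhydride is regioselective because the hindered pivaloyl carbonyl is not attacked.

Step 8
Reactants: 13 tert-butyl 4-[(4R)-4-benzyl-2-oxo-1,3-oxazolidin-3-yl]-4-oxobutanoate; 9 (3S)-6-[(tert-butyldiphenylsilyl)oxy]-3-methyl-2-methylidenehexanal
Product: 15 tert-butyl (3S,4R,6S)-3-{[(4R)-4-benzyl-2-oxo-1,3-oxazolidin-3-yl]carbonyl}-9-[(tert-butyldiphenylsilyl)oxy]-4-hydroxy-6-methyl-5-methylidenenonanoate, via silyl ether 14 (not isolated)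
Conditions: MgCl2 (20 mol%), Et3N, Me3SiCl, EtOAc, 23 °C; then 1 M HCl, THF, rt
Reagents that add atoms: none
Why: In this MgCl2-catalysed Evans anti-aldol the magnesium-chelated Z-enolate of the (R)-benzyl imide is attacked by the non-enolisable aldehyde on the face away from the benzyl group through a boat-like transition state, which forms the C6–C7 bond and sets C3 as S and C4 as R (anti), with the remote 6S centre exerting no significant bias.

Step 9
Reactants: 15 tert-butyl (3S,4R,6S)-3-{[(4R)-4-benzyl-2-oxo-1,3-oxazolidin-3-yl]carbonyl}-9-[(tert-butyldiphenylsilyl)oxy]-4-hydroxy-6-methyl-5-methylidenenonanoate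
Product: 16 tert-butyl (3S,4R,6S)-9-[(tert-butyldiphenylsilyl)oxy]-4-hydroxy-3-[methoxy(methyl)carbamoyl]-6-methyl-5-methylidenenonanoate
Conditions: MeNH(OMe)·HCl, AlMe3, CH2Cl2, −15 to 0 °C
Reagents that add atoms: N,O-dimethylhydroxylamine hydrochloride, CNOC.Cl
Why: Weinreb transamination with the aluminium amide is directed to the exocyclic imide carbonyl by the free β-hydroxyl, leaves the hindered tert-butyl ester alone at 0 °C and does not touch the α-stereocentre.

Step 10
Reactants: 16 tert-butyl (3S,4R,6S)-9-[(tert-butyldiphenylsilyl)oxy]-4-hydroxy-3-[methoxy(methyl)carbamoyl]-6-methyl-5-methylidenenonanoate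
Product: 17 tert-butyl (3S,4R,6S)-4-[(tert-butyldimethylsilyl)oxy]-9-[(tert-butyldiphenylsilyl)oxy]-3-[methoxy(methyl)carbamoyl]-6-methyl-5-methylidenenonanoate
Conditions: t-BuMe2SiOTf, 2,6-lutidine, CH2Cl2, −78 to 0 °C
Reagents that add atoms: tert-butyldimethylsilyl trifluoromethanesulfonate, CC(C)(C)[Si](C)(C)OS(=O)(=O)C(F)(F)F
Why: Silylation with the reactive triflate protects the hindered allylic C6 hydroxyl so that only the C8 oxygen can later close the lactone.

Step 11
Reactants: 17 tert-butyl (3S,4R,6S)-4-[(tert-butyldimethylsilyl)oxy]-9-[(tert-butyldiphenylsilyl)oxy]-3-[methoxy(methyl)carbamoyl]-6-methyl-5-methylidenenonanoate; 18 (2-methylprop-2-en-1-yl)magnesium chloride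
Product: 19 tert-butyl (3S,4R,6S)-4-[(tert-butyldimethylsilyl)oxy]-9-[(tert-butyldiphenylsilyl)oxy]-6-methyl-5-methylidene-3-(3-methylbut-3-enoyl)nonanoate
Conditions: THF, −78 to −20 °C; sat. NH4Cl quench at −20 °C
Reagents that add atoms: none
Why: Grignard addition to the Weinreb amide stops at the ketone because the chelated tetrahedral intermediate survives until the cold quench, which also protects the α-stereocentre and keeps the β,γ-alkene out of conjugation, while the tert-butyl ester is too hindered to react.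

Step 12
Reactants: 19 tert-butyl (3S,4R,6S)-4-[(tert-butyldimethylsilyl)oxy]-9-[(tert-butyldiphenylsilyl)oxy]-6-methyl-5-methylidene-3-(3-methylbut-3-enoyl)nonanoate
Product: 21 (4R,5R)-4-{(1R,3S)-1-[(tert-butyldimethylsilyl)oxy]-6-[(tert-butyldiphenylsilyl)oxy]-3-methyl-2-methylidenehexyl}-5-(2-methylprop-2-en-1-yl)oxolan-2-one, via hydroxy ester 20 (not isolated)
Conditions: LiBH(s-Bu)3, THF, −78 °C; then p-TsOH·H2O (10 mol%), toluene, 50 °C
Reagents that add atoms: none
Why: In this Felkin–Anh reduction the bulky hydride attacks anti to the large silyloxy-bearing branch of the adjacent stereocentre (reinforced by the β-silyloxy 1,3-effect), setting the new carbinol as 1R (anti to the CH2CO2t-Bu arm, syn to the silyl ether oxygen), and acid-catalysed transesterification then closes the cis-disubstituted γ-lactone onto this only free hydroxyl.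

Step 13
Reactants: 21 (4R,5R)-4-{(1R,3S)-1-[(tert-butyldimethylsilyl)oxy]-6-[(tert-butyldiphenylsilyl)oxy]-3-methyl-2-methylidenehexyl}-5-(2-methylprop-2-en-1-yl)oxolan-2-one
Product: 22 (3aR,4R,7aR)-4-[(tert-butyldimethylsilyl)oxy]-5-{(2S)-5-[(tert-butyldiphenylsilyl)oxy]pentan-2-yl}-6-methyl-3a,4,7,7a-tetrahydro-1-benzofuran-2(3H)-one
Conditions: second-generation Hoveyda–Grubbs catalyst (H2IMes)Cl2Ru=CH(2-i-PrO-C6H4) (15 mol% in portions), toluene (5 mM), 100 °C, Ar sparge
Reagents that add atoms: none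
Why: Ring-closing metathesis of the two 1,1-disubstituted alkenes, held close by their cis placement on the lactone, forms the tetrasubstituted C5=C10 bond with loss of ethene and creates no new stereocentre.

Step 14
Reactants: 22 (3aR,4R,7aR)-4-[(tert-butyldimethylsilyl)oxy]-5-{(2S)-5-[(tert-butyldiphenylsilyl)oxy]pentan-2-yl}-6-methyl-3a,4,7,7a-tetrahydro-1-benzofuran-2(3H)-one
Product: 25 (3aR,4R,7aR)-4-[(tert-butyldimethylsilyl)oxy]-5-{(2S)-5-[(tert-butyldiphenylsilyl)oxy]pentan-2-yl}-6-methyl-3-methylidene-3a,4,7,7a-tetrahydro-1-benzofuran-2(3H)-one, via amine 23 (not isolated), via ammonium iodide 24 (not isolated)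
Conditions: LiN(i-Pr)2 (commercial solution), THF, −78 °C; CH2=NMe2+ I−, −78 °C to rt; then MeI, MeOH, rt; then NaHCO3 (aq.), EtOAc, rt
Reagents that add atoms: N,N-dimethylmethylideneammonium iodide (Eschenmoser's salt), C=[N+](C)C.[I-]
Why: Mannich reaction of the lactone lithium enolate, N-quaternisation and β-elimination of trimethylamine give the α-methylene lactone, and the transient C3 centre is erased while the ring-fusion centres carry no acidic leaving-group arrangement.

Step 15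
Reactants: 25 (3aR,4R,7aR)-4-[(tert-butyldimethylsilyl)oxy]-5-{(2S)-5-[(tert-butyldiphenylsilyl)oxy]pentan-2-yl}-6-methyl-3-methylidene-3a,4,7,7a-tetrahydro-1-benzofuran-2(3H)-one
Product: 26 britannilactone, (3aS,4R,7aR)-4-hydroxy-5-[(2S)-5-hydroxypentan-2-yl]-6-methyl-3-methylidene-3a,4,7,7a-tetrahydro-1-benzofuran-2(3H)-one
Conditions: HF·pyridine, pyridine, THF, 0 °C to rt
Reagents that add atoms: none
Why: Buffered fluoride desilylation cleaves both silyl ethers under mildly acidic non-nucleophilic conditions that spare the α-methylene lactone and the allylic alcohol (the 3a descriptor changes only through ligand priorities).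

Step 16
Reactants: 26 britannilactone
Product: 27 1,6-O,O-diacetylbritannilactone, (3aR,4R,7aR)-5-[(2S)-5-(acetyloxy)pentan-2-yl]-6-methyl-3-methylidene-2-oxo-2,3,3a,4,7,7a-hexahydro-1-benzofuran-4-yl acetate
Conditions: Ac2O, pyridine, DMAP (cat.), CH2Cl2, 0 °C to rt
Reagents that add atoms: acetic anhydride, CC(=O)OC(C)=O
Why: DMAP-catalysed acylation esterifies both the primary and the hindered allylic secondary hydroxyl without affecting any stereocentre or the lactone.

**Compound list**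

1 | (S)-citronellol, (3S)-3,7-dimethyloct-6-en-1-ol | OCC[C@@H](C)CCC=C(C)C | starting material
2 | (3S)-3,7-dimethyloct-6-en-1-yl acetate | CC(=O)OCC[C@@H](C)CCC=C(C)C | intermediate
3 | (3S)-3-methyl-6-oxohexyl acetate | CC(=O)OCC[C@@H](C)CCC=O | intermediate
4 | (3S)-6-hydroxy-3-methylhexyl acetate | CC(=O)OCC[C@@H](C)CCCO | intermediate
5 | (3S)-6-[(tert-butyldiphenylsilyl)oxy]-3-methylhexyl acetate | CC(=O)OCC[C@@H](C)CCCO[Si](c1ccccc1)(c1ccccc1)C(C)(C)C | intermediate
6 | (3S)-6-[(tert-butyldiphenylsilyl)oxy]-3-methylhexan-1-ol | OCC[C@@H](C)CCCO[Si](c1ccccc1)(c1ccccc1)C(C)(C)C | intermediate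
7 | (3S)-6-[(tert-butyldiphenylsilyl)oxy]-3-methylhexanal | O=CC[C@@H](C)CCCO[Si](c1ccccc1)(c1ccccc1)C(C)(C)C | intermediate
8 | (3S)-6-[(tert-butyldiphenylsilyl)oxy]-2-[(dimethylamino)methyl]-3-methylhexanal (C2 epimers) | CN(C)CC(C=O)[C@@H](C)CCCO[Si](c1ccccc1)(c1ccccc1)C(C)(C)C | intermediate
9 | (3S)-6-[(tert-butyldiphenylsilyl)oxy]-3-methyl-2-methylidenehexanal | C=C(C=O)[C@@H](C)CCCO[Si](c1ccccc1)(c1ccccc1)C(C)(C)C | intermediate
10 | 4-(tert-butoxy)-4-oxobutanoic acid | CC(C)(C)OC(=O)CCC(=O)O | starting material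
11 | (4R)-4-benzyl-1,3-oxazolidin-2-one | O=C1N[C@H](Cc2ccccc2)CO1 | starting material
12 | 4-(tert-butoxy)-4-oxobutanoic 2,2-dimethylpropanoic anhydride | CC(C)(C)OC(=O)CCC(=O)OC(=O)C(C)(C)C | intermediate
13 | tert-butyl 4-[(4R)-4-benzyl-2-oxo-1,3-oxazolidin-3-yl]-4-oxobutanoate | CC(C)(C)OC(=O)CCC(=O)N1[C@H](Cc2ccccc2)COC1=O | intermediate
14 | tert-butyl (3S,4R,6S)-3-{[(4R)-4-benzyl-2-oxo-1,3-oxazolidin-3-yl]carbonyl}-9-[(tert-butyldiphenylsilyl)oxy]-6-methyl-5-methylidene-4-[(trimethylsilyl)oxy]nonanoate | CC(C)(C)OC(=O)C[C@H](C(=O)N1[C@H](Cc2ccccc2)COC1=O)[C@@H](O[Si](C)(C)C)C(=C)[C@@H](C)CCCO[Si](c1ccccc1)(c1ccccc1)C(C)(C)C | intermediate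
15 | tert-butyl (3S,4R,6S)-3-{[(4R)-4-benzyl-2-oxo-1,3-oxazolidin-3-yl]carbonyl}-9-[(tert-butyldiphenylsilyl)oxy]-4-hydroxy-6-methyl-5-methylidenenonanoate | CC(C)(C)OC(=O)C[C@H](C(=O)N1[C@H](Cc2ccccc2)COC1=O)[C@@H](O)C(=C)[C@@H](C)CCCO[Si](c1ccccc1)(c1ccccc1)C(C)(C)C | intermediate
16 | tert-butyl (3S,4R,6S)-9-[(tert-butyldiphenylsilyl)oxy]-4-hydroxy-3-[methoxy(methyl)carbamoyl]-6-methyl-5-methylidenenonanoate | CC(C)(C)OC(=O)C[C@H](C(=O)N(C)OC)[C@@H](O)C(=C)[C@@H](C)CCCO[Si](c1ccccc1)(c1ccccc1)C(C)(C)C | intermediate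
17 | tert-butyl (3S,4R,6S)-4-[(tert-butyldimethylsilyl)oxy]-9-[(tert-butyldiphenylsilyl)oxy]-3-[methoxy(methyl)carbamoyl]-6-methyl-5-methylidenenonanoate | CC(C)(C)OC(=O)C[C@H](C(=O)N(C)OC)[C@@H](O[Si](C)(C)C(C)(C)C)C(=C)[C@@H](C)CCCO[Si](c1ccccc1)(c1ccccc1)C(C)(C)C | intermediate
18 | (2-methylprop-2-en-1-yl)magnesium chloride | C=C(C)C[Mg]Cl | starting material
19 | tert-butyl (3S,4R,6S)-4-[(tert-butyldimethylsilyl)oxy]-9-[(tert-butyldiphenylsilyl)oxy]-6-methyl-5-methylidene-3-(3-methylbut-3-enoyl)nonanoate | CC(C)(C)OC(=O)C[C@H](C(=O)CC(C)=C)[C@@H](O[Si](C)(C)C(C)(C)C)C(=C)[C@@H](C)CCCO[Si](c1ccccc1)(c1ccccc1)C(C)(C)C | intermediate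
20 | tert-butyl (3R,4R,6S)-4-[(tert-butyldimethylsilyl)oxy]-9-[(tert-butyldiphenylsilyl)oxy]-3-[(1R)-1-hydroxy-3-methylbut-3-en-1-yl]-6-methyl-5-methylidenenonanoate | CC(C)(C)OC(=O)C[C@H]([C@H](O)CC(C)=C)[C@@H](O[Si](C)(C)C(C)(C)C)C(=C)[C@@H](C)CCCO[Si](c1ccccc1)(c1ccccc1)C(C)(C)C | intermediate
21 | (4R,5R)-4-{(1R,3S)-1-[(tert-butyldimethylsilyl)oxy]-6-[(tert-butyldiphenylsilyl)oxy]-3-methyl-2-methylidenehexyl}-5-(2-methylprop-2-en-1-yl)oxolan-2-one | O=C1C[C@@H]([C@@H](O[Si](C)(C)C(C)(C)C)C(=C)[C@@H](C)CCCO[Si](c2ccccc2)(c2ccccc2)C(C)(C)C)[C@@H](CC(C)=C)O1 | intermediate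
22 | (3aR,4R,7aR)-4-[(tert-butyldimethylsilyl)oxy]-5-{(2S)-5-[(tert-butyldiphenylsilyl)oxy]pentan-2-yl}-6-methyl-3a,4,7,7a-tetrahydro-1-benzofuran-2(3H)-one | O=C1C[C@H]2[C@@H](O[Si](C)(C)C(C)(C)C)C([C@@H](C)CCCO[Si](c3ccccc3)(c3ccccc3)C(C)(C)C)=C(C)C[C@H]2O1 | intermediate
23 | (3aR,4R,7aR)-4-[(tert-butyldimethylsilyl)oxy]-5-{(2S)-5-[(tert-butyldiphenylsilyl)oxy]pentan-2-yl}-3-[(dimethylamino)methyl]-6-methyl-3a,4,7,7a-tetrahydro-1-benzofuran-2(3H)-one (C3 epimers) | CN(C)CC1C(=O)O[C@@H]2CC(C)=C([C@@H](C)CCCO[Si](c3ccccc3)(c3ccccc3)C(C)(C)C)[C@H](O[Si](C)(C)C(C)(C)C)[C@H]12 | intermediate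
24 | trimethylammonium iodide of 23, {(3aR,4R,7aR)-4-[(tert-butyldimethylsilyl)oxy]-5-{(2S)-5-[(tert-butyldiphenylsilyl)oxy]pentan-2-yl}-6-methyl-2-oxo-2,3,3a,4,7,7a-hexahydro-1-benzofuran-3-yl}-N,N,N-trimethylmethanaminium iodide | C[N+](C)(C)CC1C(=O)O[C@@H]2CC(C)=C([C@@H](C)CCCO[Si](c3ccccc3)(c3ccccc3)C(C)(C)C)[C@H](O[Si](C)(C)C(C)(C)C)[C@H]12.[I-] | intermediate
25 | (3aR,4R,7aR)-4-[(tert-butyldimethylsilyl)oxy]-5-{(2S)-5-[(tert-butyldiphenylsilyl)oxy]pentan-2-yl}-6-methyl-3-methylidene-3a,4,7,7a-tetrahydro-1-benzofuran-2(3H)-one | C=C1C(=O)O[C@@H]2CC(C)=C([C@@H](C)CCCO[Si](c3ccccc3)(c3ccccc3)C(C)(C)C)[C@H](O[Si](C)(C)C(C)(C)C)[C@H]12 | intermediate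
26 | britannilactone, (3aS,4R,7aR)-4-hydroxy-5-[(2S)-5-hydroxypentan-2-yl]-6-methyl-3-methylidene-3a,4,7,7a-tetrahydro-1-benzofuran-2(3H)-one | C=C1C(=O)O[C@@H]2CC(C)=C([C@@H](C)CCCO)[C@H](O)[C@H]12 | intermediate
27 | 1,6-O,O-diacetylbritannilactone, (3aR,4R,7aR)-5-[(2S)-5-(acetyloxy)pentan-2-yl]-6-methyl-3-methylidene-2-oxo-2,3,3a,4,7,7a-hexahydro-1-benzofuran-4-yl acetate | C=C1C(=O)O[C@@H]2CC(C)=C([C@@H](C)CCCOC(C)=O)[C@H](OC(C)=O)[C@H]12 | target

**Totals**

Total step count: 16. Longest linear sequence: 15 steps (steps 1–6 and 8–16, from (S)-citronellol); step 7 is the one-step side branch.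

**Three steps most likely to fail, with fallbacks**

Risk 1, step 8 (anti-aldol). The β-ester of imide 13 can compete for magnesium and the α-branched enal 9 is hindered, so conversion or the anti ratio may be poor. The fallback replaces the auxiliary-bound metal enolate by enamine catalysis. It sets out from enal 9: L-proline (20 mol%, DMF, 4 °C) with slowly added tert-butyl 4-oxobutanoate (CC(C)(C)OC(=O)CCC=O) gives the anti cross-aldol product tert-butyl (3S,4R,6S)-9-[(tert-butyldiphenylsilyl)oxy]-3-formyl-4-hydroxy-6-methyl-5-methylidenenonanoate F1. Pinnick oxidation (NaClO2, NaH2PO4, 2-methylbut-2-ene, t-BuOH/H2O) gives (2S,3R,5S)-2-[2-(tert-butoxy)-2-oxoethyl]-8-[(tert-butyldiphenylsilyl)oxy]-3-hydroxy-5-methyl-4-methylideneoctanoic acid F2. Coupling with MeNH(OMe)·HCl (EDC·HCl, HOBt, N-methylmorpholine, CH2Cl2) comes back to the route at Weinreb amide 16.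

Risk 2, step 12 (ketone reduction). The Felkin–Anh preference could be eroded by the CH2CO2t-Bu arm, and the β,γ-unsaturated ketone can enolise. The fallback sets C8 by reagent-controlled carbonyl allylation instead of substrate-controlled reduction. It sets out from Weinreb amide 17: i-Bu2AlH (THF, −78 °C) gives tert-butyl (3S,4R,6S)-4-[(tert-butyldimethylsilyl)oxy]-9-[(tert-butyldiphenylsilyl)oxy]-3-formyl-6-methyl-5-methylidenenonanoate F3. This is treated at −78 °C in Et2O with (2-methylallyl)diisopinocampheylborane, made from (+)-Ipc2BOMe (the enantiomer derived from (−)-α-pinene) and 18, then NaOH/H2O2. The product is hydroxy ester 20, where the fallback comes back to the route before the acid-catalysed lactonisation to 21.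

Risk 3, step 13 (ring-closing metathesis). The alkene at C5 is flanked by two branched carbons, so closure to the tetrasubstituted alkene may stall. The fallback forms the same C5=C10 bond by carbonyl coupling instead of metathesis. It sets out from lactone 21: ozonolysis of both methylidene groups (O3, CH2Cl2, −78 °C; Me2S) gives (4R,5R)-4-{(1R,3S)-1-[(tert-butyldimethylsilyl)oxy]-6-[(tert-butyldiphenylsilyl)oxy]-3-methyl-2-oxohexyl}-5-(2-oxopropyl)oxolan-2-one F4. Intramolecular McMurry coupling (TiCl3(DME)1.5, Zn–Cu couple, DME, reflux, slow addition) comes back to the route at bicyclic lactone 22. This is a second choice: low-valent titanium may cleave the α-silyloxy group, and C4 becomes epimerisable next to the new ketone, so short contact times are needed.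

**Further compounds**

F1 | step 8 | tert-butyl (3S,4R,6S)-9-[(tert-butyldiphenylsilyl)oxy]-3-formyl-4-hydroxy-6-methyl-5-methylidenenonanoate | CC(C)(C)OC(=O)C[C@H](C=O)[C@@H](O)C(=C)[C@@H](C)CCCO[Si](c1ccccc1)(c1ccccc1)C(C)(C)C
F2 | step 8 | (2S,3R,5S)-2-[2-(tert-butoxy)-2-oxoethyl]-8-[(tert-butyldiphenylsilyl)oxy]-3-hydroxy-5-methyl-4-methylideneoctanoic acid | CC(C)(C)OC(=O)C[C@H](C(=O)O)[C@@H](O)C(=C)[C@@H](C)CCCO[Si](c1ccccc1)(c1ccccc1)C(C)(C)C
F3 | step 12 | tert-butyl (3S,4R,6S)-4-[(tert-butyldimethylsilyl)oxy]-9-[(tert-butyldiphenylsilyl)oxy]-3-formyl-6-methyl-5-methylidenenonanoate | CC(C)(C)OC(=O)C[C@H](C=O)[C@@H](O[Si](C)(C)C(C)(C)C)C(=C)[C@@H](C)CCCO[Si](c1ccccc1)(c1ccccc1)C(C)(C)C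
F4 | step 13 | (4R,5R)-4-{(1R,3S)-1-[(tert-butyldimethylsilyl)oxy]-6-[(tert-butyldiphenylsilyl)oxy]-3-methyl-2-oxohexyl}-5-(2-oxopropyl)oxolan-2-one | O=C1C[C@@H]([C@@H](O[Si](C)(C)C(C)(C)C)C(=O)[C@@H](C)CCCO[Si](c2ccccc2)(c2ccccc2)C(C)(C)C)[C@@H](CC(C)=O)O1
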